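## Retrosynthetic overview

1. Locants: ring A = C1–C6 (C1 OAc, C2 OAng, C3 OH and methyl C15, C4 Cl, C6 side chain); side chain C7(=C14H2)–C8(OAng)–C9–C10/C11 oxirane. Target 34 ⇐ C10–C11 epoxidation ⇐ prenyl cross-metathesis ⇐ C8 allylboration and angeloylation (both angelates from the one preformed mixed anhydride 25) ⇐ C8 aldehyde ⇐ lactone opening with C1 acetylation ⇐ chlorohydrin lactone 27.
2. 27 ⇐ chloride opening of the C3–C4 oxirane ⇐ hydroxyl-directed epoxidation ⇐ all-cis hydroxy lactone 22 ⇐ C2 inversion (oxidation, Luche reduction) ⇐ lactone 19.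
3. Feature on which the strategy rests: on ring A the C1 oxygen and the C6–C7(=C14H2)–C8 unit are cis on adjacent carbons, the retron of a cis-fused α-methylene-γ-butyrolactone (ring B: O–C1–C6–C7–C8). 19 ⇐ ring-closing allylation (C1–C6) of the 2-(methoxycarbonyl)allyl chromium from (Z,Z)-bromo ester aldehyde 16, then lactonisation C1–O→C8.
4. 16 ⇐ glycol cleavage (C1 aldehyde), transposing bromination and vinylalumination at C6, Z-selective Wittig (C3=C4), methyl ketone from L-threonate acetonide 1 (source of C2).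
5. Ring order: ring A and lactone ring B together in step 10; C3–C4 oxirane in step 14 (opened in step 17); ring B reopened in step 18; C10–C11 oxirane last (step 24).

Key step: step 10

Remark on the chemistry (assumption): with C3 tied to the nucleophile, the closed chromium transition state is taken to hold the C2 silyl ether pseudoaxial and antiperiplanar to C1=O (Cornforth-type) rather than anti to the forming bond, so the lactone forms trans to that oxygen; C2 is therefore carried as the (7S) silyl ether and inverted in steps 12 and 13.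

## Route

Step 1
Reactants: 1 methyl 3,4-O-isopropylidene-L-threonate [methyl (2R)-2-[(4S)-2,2-dimethyl-1,3-dioxolan-4-yl]-2-hydroxyacetate]
Product: 2 methyl (2R)-2-[(tert-butyldimethylsilyl)oxy]-2-[(4S)-2,2-dimethyl-1,3-dioxolan-4-yl]acetate
Conditions: TBSCl, imidazole, DMF, 25 °C
Reagents that add atoms: tert-butyldimethylsilyl chloride, CC(C)(C)[Si](C)(C)Cl
Why: Imidazole-promoted silylation of the secondary α-hydroxy ester installs the bulky, non-chelating ether at the future C2 without touching a stereocentre.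

Step 2
Reactants: 2 silyl ether ester
Product: 4 (1R)-1-[(tert-butyldimethylsilyl)oxy]-1-[(4S)-2,2-dimethyl-1,3-dioxolan-4-yl]propan-2-one, via Weinreb amide 3 (not isolated)
Conditions: MeNH(OMe)·HCl, i-PrMgCl, THF, −20 °C; then MeMgBr, −20 → 0 °C; aq. NH4Cl
Reagents that add atoms: methylmagnesium bromide, C[Mg]Br; N,O-dimethylhydroxylamine hydrochloride, CNOC.Cl (its atoms are carried by 3 only)
Why: One-pot Weinreb ketone synthesis, in which the magnesium amide turns the ester into the N-methoxy-N-methylamide and its chelated adduct with MeMgBr stops at the ketone stage, which also shields the α-silyloxy centre from enolisation.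

Step 3
Reactants: 5 (3-bromopropoxy)(tert-butyl)dimethylsilane
Product: 6 {3-[(tert-butyldimethylsilyl)oxy]propyl}triphenylphosphonium bromide
Conditions: PPh3, MeCN, 80 °C
Reagents that add atoms: triphenylphosphine, c1ccc(cc1)P(c1ccccc1)c1ccccc1
Why: SN2 quaternisation of the phosphine by the unhindered primary bromide gives the Wittig salt; no stereocentre is involved.

Step 4
Reactants: 4 methyl ketone; 6 phosphonium salt
Product: 8 (4S)-4-[(1S,2Z)-1,5-bis[(tert-butyldimethylsilyl)oxy]-2-methylpent-2-en-1-yl]-2,2-dimethyl-1,3-dioxolane, via phosphorus ylide 7 (not isolated)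
Conditions: 6, NaN(SiMe3)2, THF, 0 °C; then 4, −78 → 25 °C
Reagents that add atoms: none
Why: Wittig olefination of an α-alkoxy methyl ketone with a non-stabilised ylide, a combination known to place the ylide chain cis to the oxygen-bearing carbon, should set the (Z)-C3=C4 alkene (C5 cis to C2), and the salt-free, cold conditions should leave the C2 centre unepimerised.

Step 5
Reactants: 8 bis-silyl ether
Product: 9 (3Z,5S)-5-[(tert-butyldimethylsilyl)oxy]-5-[(4S)-2,2-dimethyl-1,3-dioxolan-4-yl]-4-methylpent-3-en-1-ol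
Conditions: HF·pyridine, pyridine, THF, 0 °C
Reagents that add atoms: none
Why: Buffered fluoride desilylation is much faster at the unhindered primary ether than at the hindered secondary allylic one, and the acetonide is stable to it.

Step 6
Reactants: 9 homoallylic alcohol
Product: 10 (3Z,5S)-5-[(tert-butyldimethylsilyl)oxy]-5-[(4S)-2,2-dimethyl-1,3-dioxolan-4-yl]-4-methylpent-3-enal
Conditions: Dess–Martin periodinane, NaHCO3, CH2Cl2, 0 → 25 °C
Reagents that add atoms: none
Why: Dess–Martin oxidation under buffered, near-neutral conditions should give the β,γ-unsaturated aldehyde without moving the alkene into conjugation; the crude aldehyde is used at once.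

Step 7
Reactants: 10 skipped enal; 11 methyl propiolate
Product: 13 methyl (5Z,7S)-7-[(tert-butyldimethylsilyl)oxy]-7-[(4S)-2,2-dimethyl-1,3-dioxolan-4-yl]-3-hydroxy-6-methyl-2-methylidenehept-5-enoate (both C3 epimers), via vinylalane 12 (not isolated)
Conditions: i-Bu2AlH, N-methylmorpholine N-oxide, THF, 0 °C; 11, 0 °C; then 10, 0 → 25 °C; aq. NH4Cl
Reagents that add atoms: none
Why: Vinylalumination, in which 1,4-hydroalumination of the propiolate gives the α-aluminoacrylate that adds to the aldehyde, delivers the Baylis–Hillman-type adduct quickly and without amine base, so the sensitive enal is not isomerised; the new carbinol centre forms as a mixture that step 8 erases.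

Step 8
Reactants: 13 hydroxy acrylate
Product: 14 methyl (2Z,5Z,7S)-2-(bromomethyl)-7-[(tert-butyldimethylsilyl)oxy]-7-[(4S)-2,2-dimethyl-1,3-dioxolan-4-yl]-6-methylhepta-2,5-dienoate
Conditions: N-bromosuccinimide, Me2S, CH2Cl2, 0 → 25 °C
Reagents that add atoms: N-bromosuccinimide, O=C1CCC(=O)N1Br
Why: Corey–Kim-type activation of the allylic alcohol followed by SN2′ attack of bromide at C14 is the known transposing bromination of Baylis–Hillman adducts and should give the more stable (Z)-2-(bromomethyl)alk-2-enoate (C5 cis to CH2Br) under neutral conditions.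

Step 9
Reactants: 14 acetonide bromide
Product: 16 methyl (2Z,5Z,7S)-2-(bromomethyl)-7-[(tert-butyldimethylsilyl)oxy]-6-methyl-8-oxoocta-2,5-dienoate, via diol 15 (not isolated)
Conditions: H5IO6, EtOAc, 25 °C
Reagents that add atoms: none
Why: Periodic acid hydrolyses the terminal acetonide and cleaves the freed 1,2-diol in the same pot (glycol cleavage), so the C1 aldehyde is released without base and the α-silyloxy centre, the allylic bromide and the skipped diene should survive.

Step 10
Reactants: 16 (Z,Z)-bromo ester aldehyde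
Product: 19 (3aR,7S,7aS)-7-[(tert-butyldimethylsilyl)oxy]-6-methyl-3-methylidene-3a,4,7,7a-tetrahydro-1-benzofuran-2(3H)-one, via allylchromium species 17 (not isolated), via chromium alkoxide 18 (not isolated)
Conditions: CrCl2 (6 equiv), THF, 25 °C, slow addition of 16 (final 5 mM); then aq. NH4Cl
Reagents that add atoms: none
Why: Divalent chromium (two CrCl2) reduces the C14–Br bond to the 2-(methoxycarbonyl)allyl chromium species 17 (trivalent chromium), which adds through C6 to the C1 aldehyde with allylic transposition in a closed chair (Zimmerman–Traxler) transition state, and the C1 alkoxide 18 then acylates at C8 with loss of methoxide; the closest known reaction type is the intramolecular Nozaki–Hiyama (Barbier) allylation of 2-(bromomethyl)acrylates to α-methylene-γ-butyrolactones. Ring A closes in the 6-exo-trig mode at the aldehyde, with the (Z)-C3=C4 alkene holding C2 and C5 cis, and ring B closes in the 5-exo-trig mode by acyl substitution. C6 is controlled by the (Z)-C6=C7 geometry, which the ester-bearing allyl metal retains: C5 sits axial and C2 equatorial in the chair, a cis-decalin-like array that makes C1–O and C6–C7 cis (C1–O axial on ring A) and hence the lactone cis-fused. C1 is controlled by C2: because C3 is tied to the nucleophile, an anti (Felkin) placement of the silyloxy group would make it pseudoequatorial, eclipsed with the C15 methyl and gauche to the metal-bound oxygen, so the Cornforth-type array with C2–O pseudoaxial and antiperiplanar to C1=O is expected to be favoured and both new centres should form trans to the C2 oxygen. The step needs this facial selectivity, the cis ring fusion and ring closure ahead of intermolecular coupling; the bulky non-chelating silyl ether next to the methyl-bearing alkene carbon, the (Z,Z)-diene geometry and slow addition at high dilution are what secure them.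

Step 11
Reactants: 19 silyl ether lactone
Product: 20 (3aR,7S,7aS)-7-hydroxy-6-methyl-3-methylidene-3a,4,7,7a-tetrahydro-1-benzofuran-2(3H)-one
Conditions: HF·pyridine, THF, 0 → 25 °C
Reagents that add atoms: none
Why: Acidic fluoride cleaves the secondary allylic silyl ether and avoids the basic conditions under which the α-methylene lactone would take up nucleophiles.

Step 12
Reactants: 20 allylic alcohol (C2–OH trans to the lactone oxygen)
Product: 21 (3aR,7aS)-6-methyl-3-methylidene-3a,4-dihydro-1-benzofuran-2,7(3H,7aH)-dione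
Conditions: Dess–Martin periodinane, NaHCO3, CH2Cl2, 0 °C
Reagents that add atoms: none
Why: Dess–Martin oxidation of the allylic alcohol gives the cyclohexenone and erases the C2 centre once it has steered the ring closure.

Step 13
Reactants: 21 enone lactone
Product: 22 (3aR,7R,7aS)-7-hydroxy-6-methyl-3-methylidene-3a,4,7,7a-tetrahydro-1-benzofuran-2(3H)-one (all-cis)
Conditions: NaBH4, CeCl3·7H2O, MeOH, −78 °C
Reagents that add atoms: none
Why: Luche 1,2-reduction should deliver hydride to the convex face of the cis-fused bicycle, anti to the adjacent C1–O bond, so the new C2–OH is cis to the lactone oxygen as the target requires, and the short reaction at low temperature should spare the α-methylene lactone.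

Step 14
Reactants: 22 all-cis allylic alcohol
Product: 23 3,4-epoxy-2-hydroxy lactone (1S,2S,3S,4R,6R; oxirane across C3–C4 on the face of the C2 hydroxyl)
Conditions: VO(acac)2 (5 mol %), t-BuOOH, CH2Cl2, 0 → 25 °C
Reagents that add atoms: tert-butyl hydroperoxide, CC(C)(C)OO
Why: Vanadium-catalysed, hydroxyl-directed epoxidation delivers oxygen to the C3=C4 face syn to the C2–OH and so sets C3 and C4, while the electron-poor α-methylene alkene is inert to this reagent.

Step 15
Reactants: 24 angelic acid [(2Z)-2-methylbut-2-enoic acid]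
Product: 25 (2Z)-2-methylbut-2-enoic 2,4,6-trichlorobenzoic anhydride (angeloyl mixed anhydride)
Conditions: 2,4,6-trichlorobenzoyl chloride, Et3N, toluene, 0 → 25 °C; filter off Et3N·HCl, concentrate; kept as a toluene stock solution at −20 °C
Reagents that add atoms: 2,4,6-trichlorobenzoyl chloride, O=C(Cl)c1c(Cl)cc(Cl)cc1Cl
Why: Acyl substitution at the aroyl chloride by triethylammonium angelate, the activation half of the Yamaguchi esterification, gives the mixed anhydride under conditions too mild to isomerise the (Z)-alkene, involves no stereocentre, and provides in one batch the acylating agent for both later angeloylations.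

Step 16
Reactants: 23 epoxy alcohol; 25 angeloyl mixed anhydride
Product: 26 3,4-epoxy-2-angeloyloxy lactone (1S,2S,3R,4R,6R)
Conditions: 25 (3 equiv), Et3N, toluene, 70 °C
Reagents that add atoms: none
Why: Yamaguchi-type acylation by the preformed mixed anhydride, whose aroyl carbonyl is shielded by two ortho chlorines so that the alcohol attacks the angeloyl carbonyl, is the usual way to esterify hindered alcohols with angelic acid with little Z→E isomerisation, the amine buffers the released acid away from the oxirane, and acylating C2 while the C1 oxygen is still locked in the lactone rules out acyl migration.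

Step 17
Reactants: 26 epoxy angelate
Product: 27 4-chloro-3-hydroxy-2-angeloyloxy lactone (1S,2S,3S,4S,6R)
Conditions: HCl (2 M in Et2O), CH2Cl2, −40 → 0 °C
Reagents that add atoms: hydrogen chloride, Cl
Why: Acid-promoted epoxide opening by chloride should occur at C4 with inversion, because trans-diaxial (Fürst–Plattner) opening in the chair that keeps C7 and the C2 ester equatorial, the lower substitution at C4 and the inductive deactivation of C3 by the C2 acyloxy group all point to that carbon, leaving the C3–OH with its configuration.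

Step 18
Reactants: 27 chlorohydrin lactone
Product: 28 C8 N-methoxy-N-methylamide with free C1–OH (1S,2S,3S,4S,6R)
Conditions: AlMe3, MeNH(OMe)·HCl, CH2Cl2, 0 → 25 °C; then aq. potassium sodium tartrate
Reagents that add atoms: N,O-dimethylhydroxylamine hydrochloride, CNOC.Cl
Why: Weinreb aminolysis by the aluminium amide, a hard nucleophile that adds 1,2, opens the unhindered lactone much faster than it attacks the hindered conjugated angelate, freeing C1–OH and leaving C8 at the amide level.

Step 19
Reactants: 28 hydroxy amide (used crude)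
Product: 29 C1 acetate of the N-methoxy-N-methylamide (1S,2S,3S,4S,6R)
Conditions: Ac2O, pyridine, 4-(dimethylamino)pyridine (cat.), CH2Cl2, 0 → 25 °C
Reagents that add atoms: acetic anhydride, CC(=O)OC(C)=O
Why: Nucleophile-catalysed acetylation of the secondary C1–OH, done immediately to forestall relactonisation, leaves the tertiary C3–OH untouched.

Step 20
Reactants: 29 acetate amide
Product: 30 C8 aldehyde (2-substituted propenal; 1S,2S,3S,4S,6R)
Conditions: Cp2Zr(H)Cl, THF, 25 °C
Reagents that add atoms: none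
Why: Hydrozirconation of the amide carbonyl gives a stable zirconated hemiaminal that releases the aldehyde on work-up, a reduction that tolerates the acetate, the angelate and the alkyl chloride.

Step 21
Reactants: 30 enal
Product: 31 (8S)-homoallylic alcohol (1S,2S,3S,4S,6R,8S)
Conditions: (−)-Ipc2B(allyl), Et2O, −78 °C; then ethanolamine, 25 °C
Reagents that add atoms: (−)-B-allyldiisopinocampheylborane, C=CCB([C@H]1[C@H](C)[C@H]2C[C@@H](C1)C2(C)C)[C@H]1[C@H](C)[C@H]2C[C@@H](C1)C2(C)C
Why: Brown asymmetric allylboration with the reagent from (+)-α-pinene adds the allyl group to the Si face of the aldehyde through a chair transition state and should set C8 as S under reagent control, and the non-oxidative work-up protects the esters and the chlorohydrin.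

Step 22
Reactants: 31 homoallylic alcohol; 25 angeloyl mixed anhydride
Product: 32 C2,C8-bis(angelate) with terminal C10 alkene (1S,2S,3S,4S,6R,8S)
Conditions: 25 (1.5 equiv), Et3N, 4-(dimethylamino)pyridine (cat.), toluene, 25 °C
Reagents that add atoms: none
Why: Yamaguchi-type acylation of the unhindered allylic C8–OH by the preformed mixed anhydride should proceed at room temperature, where the angeloyl unit keeps its geometry and the tertiary C3–OH does not react.

Step 23
Reactants: 32 terminal alkene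
Product: 33 prenyl compound (C10=C11 alkene; 1S,2S,3S,4S,6R,8S)
Conditions: 2-methylbut-2-ene, second-generation Grubbs catalyst RuCl2(=CHPh)(H2IMes)(PCy3) (5 mol %), CH2Cl2, 40 °C
Reagents that add atoms: 2-methylbut-2-ene, CC=C(C)C
Why: Olefin cross-metathesis of the monosubstituted C10 alkene with excess 2-methylbut-2-ene installs the dimethylated terminus, while the 1,1-disubstituted C7=C14 alkene and the trisubstituted angelate alkenes are too hindered or too electron-poor to take part.

Step 24
Reactants: 33 prenyl compound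
Product: 34 CNP0313121.1, (1S,2S,3S,4S,6R,8S,10S)-1-acetoxy-2,8-bis(angeloyloxy)-4-chloro-10,11-epoxybisabol-7(14)-en-3-ol
Conditions: L-fructose-derived Shi ketone (1,2:4,5-di-O-isopropylidene-β-L-erythro-2,3-hexodiulo-2,6-pyranose, 1 equiv), Oxone (2KHSO5·KHSO4·K2SO4), NaHCO3, Bu4NHSO4, MeCN/(MeO)2CH2/H2O, pH 8, 0 °C
Reagents that add atoms: potassium peroxymonosulfate, [K+].OOS(=O)(=O)[O-]
Why: Shi asymmetric epoxidation, in which the chiral dioxirane attacks the electron-rich trisubstituted C10=C11 alkene through a spiro transition state, should give the (10S)-oxirane under catalyst control, and the near-neutral protocol is chosen so that the trans-diaxial chlorohydrin does not reclose while the conjugated and 1,1-disubstituted alkenes stay untouched.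

## Compound list

1 | methyl 3,4-O-isopropylidene-L-threonate, methyl (2R)-2-[(4S)-2,2-dimethyl-1,3-dioxolan-4-yl]-2-hydroxyacetate | COC(=O)[C@H](O)[C@@H]1COC(C)(C)O1 | starting material
2 | methyl (2R)-2-[(tert-butyldimethylsilyl)oxy]-2-[(4S)-2,2-dimethyl-1,3-dioxolan-4-yl]acetate | COC(=O)[C@H](O[Si](C)(C)C(C)(C)C)[C@@H]1COC(C)(C)O1 | intermediate
3 | (2R)-2-[(tert-butyldimethylsilyl)oxy]-2-[(4S)-2,2-dimethyl-1,3-dioxolan-4-yl]-N-methoxy-N-methylacetamide (not isolated) | CON(C)C(=O)[C@H](O[Si](C)(C)C(C)(C)C)[C@@H]1COC(C)(C)O1 | intermediate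
4 | (1R)-1-[(tert-butyldimethylsilyl)oxy]-1-[(4S)-2,2-dimethyl-1,3-dioxolan-4-yl]propan-2-one | CC(=O)[C@H](O[Si](C)(C)C(C)(C)C)[C@@H]1COC(C)(C)O1 | intermediate
5 | (3-bromopropoxy)(tert-butyl)dimethylsilane | CC(C)(C)[Si](C)(C)OCCCBr | starting material
6 | {3-[(tert-butyldimethylsilyl)oxy]propyl}triphenylphosphonium bromide | CC(C)(C)[Si](C)(C)OCCC[P+](c1ccccc1)(c1ccccc1)c1ccccc1.[Br-] | intermediate
7 | {3-[(tert-butyldimethylsilyl)oxy]propylidene}triphenylphosphorane (not isolated) | CC(C)(C)[Si](C)(C)OCCC=P(c1ccccc1)(c1ccccc1)c1ccccc1 | intermediate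
8 | (4S)-4-[(1S,2Z)-1,5-bis[(tert-butyldimethylsilyl)oxy]-2-methylpent-2-en-1-yl]-2,2-dimethyl-1,3-dioxolane | CC(C)(C)[Si](C)(C)OCC/C=C(C)\[C@H](O[Si](C)(C)C(C)(C)C)[C@@H]1COC(C)(C)O1 | intermediate
9 | (3Z,5S)-5-[(tert-butyldimethylsilyl)oxy]-5-[(4S)-2,2-dimethyl-1,3-dioxolan-4-yl]-4-methylpent-3-en-1-ol | OCC/C=C(C)\[C@H](O[Si](C)(C)C(C)(C)C)[C@@H]1COC(C)(C)O1 | intermediate
10 | (3Z,5S)-5-[(tert-butyldimethylsilyl)oxy]-5-[(4S)-2,2-dimethyl-1,3-dioxolan-4-yl]-4-methylpent-3-enal | O=CC/C=C(C)\[C@H](O[Si](C)(C)C(C)(C)C)[C@@H]1COC(C)(C)O1 | intermediate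
11 | methyl propiolate | C#CC(=O)OC | starting material
12 | methyl 2-(diisobutylalumanyl)prop-2-enoate (not isolated) | C=C(C(=O)OC)[Al](CC(C)C)CC(C)C | intermediate
13 | methyl (5Z,7S)-7-[(tert-butyldimethylsilyl)oxy]-7-[(4S)-2,2-dimethyl-1,3-dioxolan-4-yl]-3-hydroxy-6-methyl-2-methylidenehept-5-enoate (C3 epimers) | C=C(C(=O)OC)C(O)C/C=C(C)\[C@H](O[Si](C)(C)C(C)(C)C)[C@@H]1COC(C)(C)O1 | intermediate
14 | methyl (2Z,5Z,7S)-2-(bromomethyl)-7-[(tert-butyldimethylsilyl)oxy]-7-[(4S)-2,2-dimethyl-1,3-dioxolan-4-yl]-6-methylhepta-2,5-dienoate | BrC/C(C(=O)OC)=C\C/C=C(C)\[C@H](O[Si](C)(C)C(C)(C)C)[C@@H]1COC(C)(C)O1 | intermediate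
15 | methyl (2Z,5Z,7S,8S)-2-(bromomethyl)-7-[(tert-butyldimethylsilyl)oxy]-8,9-dihydroxy-6-methylnona-2,5-dienoate (not isolated) | BrC/C(C(=O)OC)=C\C/C=C(C)\[C@H](O[Si](C)(C)C(C)(C)C)[C@@H](O)CO | intermediate
16 | methyl (2Z,5Z,7S)-2-(bromomethyl)-7-[(tert-butyldimethylsilyl)oxy]-6-methyl-8-oxoocta-2,5-dienoate (key-step precursor) | BrC/C(C(=O)OC)=C\C/C=C(C)\[C@H](O[Si](C)(C)C(C)(C)C)C=O | intermediate
17 | methyl (2Z,5Z,7S)-7-[(tert-butyldimethylsilyl)oxy]-2-[(dichlorochromio)methyl]-6-methyl-8-oxoocta-2,5-dienoate (allyl–CrCl2 species, not isolated) | Cl[Cr](Cl)C/C(C(=O)OC)=C\C/C=C(C)\[C@H](O[Si](C)(C)C(C)(C)C)C=O | intermediate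
18 | OCrCl2 alkoxide of methyl 2-[(1R,5S,6S)-5-[(tert-butyldimethylsilyl)oxy]-6-hydroxy-4-methylcyclohex-3-en-1-yl]prop-2-enoate (not isolated) | C=C(C(=O)OC)[C@H]1CC=C(C)[C@H](O[Si](C)(C)C(C)(C)C)[C@H]1O[Cr](Cl)Cl | intermediate
19 | (3aR,7S,7aS)-7-[(tert-butyldimethylsilyl)oxy]-6-methyl-3-methylidene-3a,4,7,7a-tetrahydro-1-benzofuran-2(3H)-one (key-step product) | C=C3[C@H]1CC=C(C)[C@H](O[Si](C)(C)C(C)(C)C)[C@H]1OC3=O | intermediate
20 | (3aR,7S,7aS)-7-hydroxy-6-methyl-3-methylidene-3a,4,7,7a-tetrahydro-1-benzofuran-2(3H)-one | C=C3[C@H]1CC=C(C)[C@H](O)[C@H]1OC3=O | intermediate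
21 | (3aR,7aS)-6-methyl-3-methylidene-3a,4-dihydro-1-benzofuran-2,7(3H,7aH)-dione | C=C3[C@H]1CC=C(C)C(=O)[C@H]1OC3=O | intermediate
22 | (3aR,7R,7aS)-7-hydroxy-6-methyl-3-methylidene-3a,4,7,7a-tetrahydro-1-benzofuran-2(3H)-one (all-cis) | C=C3[C@H]1CC=C(C)[C@@H](O)[C@H]1OC3=O | intermediate
23 | 3,4-epoxy-2-hydroxy lactone (1S,2S,3S,4R,6R), oxirane cis to C2–OH | C=C3[C@H]1C[C@H]2O[C@@]2(C)[C@@H](O)[C@H]1OC3=O | intermediate
24 | angelic acid, (2Z)-2-methylbut-2-enoic acid | C/C=C(/C)C(=O)O | starting material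
25 | (2Z)-2-methylbut-2-enoic 2,4,6-trichlorobenzoic anhydride (angeloyl mixed anhydride) | C/C=C(/C)C(=O)OC(=O)c1c(Cl)cc(Cl)cc1Cl | intermediate
26 | 3,4-epoxy-2-angeloyloxy lactone (1S,2S,3R,4R,6R) | C=C3[C@H]1C[C@H]2O[C@@]2(C)[C@@H](OC(=O)/C(C)=C\C)[C@H]1OC3=O | intermediate
27 | 4-chloro-3-hydroxy-2-angeloyloxy lactone (1S,2S,3S,4S,6R) | C=C3[C@H]1C[C@H](Cl)[C@@](C)(O)[C@@H](OC(=O)/C(C)=C\C)[C@H]1OC3=O | intermediate
28 | C8 N-methoxy-N-methylamide, C1–OH free, C2 angelate, C3–OH, C4–Cl (1S,2S,3S,4S,6R) | C=C(C(=O)N(C)OC)[C@H]1C[C@H](Cl)[C@@](C)(O)[C@@H](OC(=O)/C(C)=C\C)[C@H]1O | intermediate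
29 | C1 acetate of 28 (1S,2S,3S,4S,6R) | C=C(C(=O)N(C)OC)[C@H]1C[C@H](Cl)[C@@](C)(O)[C@@H](OC(=O)/C(C)=C\C)[C@H]1OC(C)=O | intermediate
30 | C8 aldehyde, 2-(ring A)propenal with C1 acetate and C2 angelate (1S,2S,3S,4S,6R) | C=C(C=O)[C@H]1C[C@H](Cl)[C@@](C)(O)[C@@H](OC(=O)/C(C)=C\C)[C@H]1OC(C)=O | intermediate
31 | (8S)-homoallylic alcohol (1S,2S,3S,4S,6R,8S) | C=C([C@H](CC=C)O)[C@H]1C[C@H](Cl)[C@@](C)(O)[C@@H](OC(=O)/C(C)=C\C)[C@H]1OC(C)=O | intermediate
32 | C2,C8-bis(angelate) with terminal C10 alkene (1S,2S,3S,4S,6R,8S) | C=C([C@H](CC=C)OC(=O)/C(C)=C\C)[C@H]1C[C@H](Cl)[C@@](C)(O)[C@@H](OC(=O)/C(C)=C\C)[C@H]1OC(C)=O | intermediate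
33 | prenyl compound, C10=C11 alkene (1S,2S,3S,4S,6R,8S) | C=C([C@H](CC=C(C)C)OC(=O)/C(C)=C\C)[C@H]1C[C@H](Cl)[C@@](C)(O)[C@@H](OC(=O)/C(C)=C\C)[C@H]1OC(C)=O | intermediate
34 | CNP0313121.1, (1S,2S,3S,4S,6R,8S,10S)-1-acetoxy-2,8-bis(angeloyloxy)-4-chloro-10,11-epoxybisabol-7(14)-en-3-ol | C=C([C@H](C[C@@H]1OC1(C)C)OC(=O)/C(C)=C\C)[C@H]1C[C@H](Cl)[C@@](C)(O)[C@@H](OC(=O)/C(C)=C\C)[C@H]1OC(C)=O | target

## Step count and risks

Total step count: 24. Longest linear sequence: 22 steps (1 to 34 through steps 1, 2, 4–14 and 16–24; step 3, which makes the phosphonium salt 6, and step 15, which makes the acylating agent 25, are side branches).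

Steps most likely to fail:

1. Step 10. C6 may add to the other face of the aldehyde (the acyclic Felkin course, both new centres cis to the silyl ether), or to both faces, and ring closure may lose out to intermolecular coupling. Fallback: switch to the series in which the cis course gives the target configuration and drop the C2 correction. It sets out from 1. Mitsunobu inversion (4-nitrobenzoic acid, PPh3, diisopropyl azodicarboxylate, THF) would give the 4-nitrobenzoate F1, and methanolysis (K2CO3, MeOH, 0 °C) the (2S)-hydroxy ester F2. Steps 1, 2 and 4–9, unchanged, would then lead through the silyl ether F3, the Weinreb amide F4 (not isolated), the methyl ketone F5, the (Z)-alkene F6, the homoallylic alcohol F7, the skipped enal F8, the hydroxy acrylate F9, the acetonide bromide F10 and the diol F11 (not isolated) to the (7R)-bromo ester aldehyde F12. Ring closure with CrCl2 as in step 10 would pass through the allylchromium species F13 and the chromium alkoxide F14 to the all-cis silyl ether lactone F15. Desilylation with HF·pyridine comes back to the route at 22, so steps 12 and 13 fall away.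

2. Step 16. Acylation of the hindered C2–OH may stall, and long heating with base may isomerise the angeloyl unit to the tigloyl unit. Fallback: build the Z-alkene on the ester after acylation with a saturated, more reactive acid. It sets out from 23. Esterification with 2-(diphenoxyphosphoryl)propanoic acid (N-ethyl-N′-(3-dimethylaminopropyl)carbodiimide hydrochloride, 4-(dimethylamino)pyridine, CH2Cl2) would give the phosphonopropanoate F16. A Z-selective Horner–Wadsworth–Emmons reaction of this diaryl phosphonate with acetaldehyde (NaH, THF, −78 °C) comes back to the route at 26.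

3. Step 24. The trans-diaxial chlorohydrin may reclose to the C3–C4 oxirane in the buffered medium, or oxidation at pH 8 may be slow enough for ketone decomposition to outrun it. Fallback: mask the tertiary hydroxyl so that the catalytic, more basic protocol can be used. It sets out from 33. Silylation (Me3SiOTf, 2,6-lutidine, CH2Cl2, −78 °C) would give the trimethylsilyl ether F17. Epoxidation with the same ketone (30 mol %) and Oxone at pH 10.5 (K2CO3 buffer, 0 °C) would give the epoxy silyl ether F18. Buffered fluoride (Bu4NF, AcOH, THF, 0 °C) comes back to the route at 34.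

Further compounds
F1 | step 10 | methyl (2S)-2-[(4S)-2,2-dimethyl-1,3-dioxolan-4-yl]-2-[(4-nitrobenzoyl)oxy]acetate | COC(=O)[C@@H](OC(=O)c1ccc(cc1)[N+](=O)[O-])[C@@H]1COC(C)(C)O1
F2 | step 10 | methyl (2S)-2-[(4S)-2,2-dimethyl-1,3-dioxolan-4-yl]-2-hydroxyacetate (methyl 3,4-O-isopropylidene-L-erythronate) | COC(=O)[C@@H](O)[C@@H]1COC(C)(C)O1
F3 | step 10 | methyl (2S)-2-[(tert-butyldimethylsilyl)oxy]-2-[(4S)-2,2-dimethyl-1,3-dioxolan-4-yl]acetate | COC(=O)[C@@H](O[Si](C)(C)C(C)(C)C)[C@@H]1COC(C)(C)O1
F4 | step 10 | (2S)-2-[(tert-butyldimethylsilyl)oxy]-2-[(4S)-2,2-dimethyl-1,3-dioxolan-4-yl]-N-methoxy-N-methylacetamide | CON(C)C(=O)[C@@H](O[Si](C)(C)C(C)(C)C)[C@@H]1COC(C)(C)O1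
F5 | step 10 | (1S)-1-[(tert-butyldimethylsilyl)oxy]-1-[(4S)-2,2-dimethyl-1,3-dioxolan-4-yl]propan-2-one | CC(=O)[C@@H](O[Si](C)(C)C(C)(C)C)[C@@H]1COC(C)(C)O1
F6 | step 10 | (4S)-4-[(1R,2Z)-1,5-bis[(tert-butyldimethylsilyl)oxy]-2-methylpent-2-en-1-yl]-2,2-dimethyl-1,3-dioxolane | CC(C)(C)[Si](C)(C)OCC/C=C(C)\[C@@H](O[Si](C)(C)C(C)(C)C)[C@@H]1COC(C)(C)O1
F7 | step 10 | (3Z,5R)-5-[(tert-butyldimethylsilyl)oxy]-5-[(4S)-2,2-dimethyl-1,3-dioxolan-4-yl]-4-methylpent-3-en-1-ol | OCC/C=C(C)\[C@@H](O[Si](C)(C)C(C)(C)C)[C@@H]1COC(C)(C)O1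
F8 | step 10 | (3Z,5R)-5-[(tert-butyldimethylsilyl)oxy]-5-[(4S)-2,2-dimethyl-1,3-dioxolan-4-yl]-4-methylpent-3-enal | O=CC/C=C(C)\[C@@H](O[Si](C)(C)C(C)(C)C)[C@@H]1COC(C)(C)O1
F9 | step 10 | methyl (5Z,7R)-7-[(tert-butyldimethylsilyl)oxy]-7-[(4S)-2,2-dimethyl-1,3-dioxolan-4-yl]-3-hydroxy-6-methyl-2-methylidenehept-5-enoate (C3 epimers) | C=C(C(=O)OC)C(O)C/C=C(C)\[C@@H](O[Si](C)(C)C(C)(C)C)[C@@H]1COC(C)(C)O1
F10 | step 10 | methyl (2Z,5Z,7R)-2-(bromomethyl)-7-[(tert-butyldimethylsilyl)oxy]-7-[(4S)-2,2-dimethyl-1,3-dioxolan-4-yl]-6-methylhepta-2,5-dienoate | BrC/C(C(=O)OC)=C\C/C=C(C)\[C@@H](O[Si](C)(C)C(C)(C)C)[C@@H]1COC(C)(C)O1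
F11 | step 10 | methyl (2Z,5Z,7R,8S)-2-(bromomethyl)-7-[(tert-butyldimethylsilyl)oxy]-8,9-dihydroxy-6-methylnona-2,5-dienoate | BrC/C(C(=O)OC)=C\C/C=C(C)\[C@@H](O[Si](C)(C)C(C)(C)C)[C@@H](O)CO
F12 | step 10 | methyl (2Z,5Z,7R)-2-(bromomethyl)-7-[(tert-butyldimethylsilyl)oxy]-6-methyl-8-oxoocta-2,5-dienoate | BrC/C(C(=O)OC)=C\C/C=C(C)\[C@@H](O[Si](C)(C)C(C)(C)C)C=O
F13 | step 10 | methyl (2Z,5Z,7R)-7-[(tert-butyldimethylsilyl)oxy]-2-[(dichlorochromio)methyl]-6-methyl-8-oxoocta-2,5-dienoate | Cl[Cr](Cl)C/C(C(=O)OC)=C\C/C=C(C)\[C@@H](O[Si](C)(C)C(C)(C)C)C=O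
F14 | step 10 | OCrCl2 alkoxide of methyl 2-[(1R,5R,6S)-5-[(tert-butyldimethylsilyl)oxy]-6-hydroxy-4-methylcyclohex-3-en-1-yl]prop-2-enoate | C=C(C(=O)OC)[C@H]1CC=C(C)[C@@H](O[Si](C)(C)C(C)(C)C)[C@H]1O[Cr](Cl)Cl
F15 | step 10 | (3aR,7R,7aS)-7-[(tert-butyldimethylsilyl)oxy]-6-methyl-3-methylidene-3a,4,7,7a-tetrahydro-1-benzofuran-2(3H)-one | C=C3[C@H]1CC=C(C)[C@@H](O[Si](C)(C)C(C)(C)C)[C@H]1OC3=O
F16 | step 16 | 3,4-epoxy lactone 23 esterified at C2–O with 2-(diphenoxyphosphoryl)propanoic acid (epimers at the phosphonate carbon) | C=C3[C@H]1C[C@H]2O[C@@]2(C)[C@@H](OC(=O)C(C)P(=O)(Oc4ccccc4)Oc4ccccc4)[C@H]1OC3=O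
F17 | step 24 | C3-O-trimethylsilyl ether of 33 | C=C([C@H](CC=C(C)C)OC(=O)/C(C)=C\C)[C@H]1C[C@H](Cl)[C@@](C)(O[Si](C)(C)C)[C@@H](OC(=O)/C(C)=C\C)[C@H]1OC(C)=O
F18 | step 24 | C3-O-trimethylsilyl ether of 34 | C=C([C@H](C[C@@H]1OC1(C)C)OC(=O)/C(C)=C\C)[C@H]1C[C@H](Cl)[C@@](C)(O[Si](C)(C)C)[C@@H](OC(=O)/C(C)=C\C)[C@H]1OC(C)=O
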